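**Retrosynthetic overview**
1. Numbering: ring C1(=O), C2(OMe), C3(OH), C4(=O), C5(CH3), C6(side chain); side chain C1' (on C6) to C24'. No ring is formed in the route: the carbocycle comes from orcinol and becomes the quinone ring last, by oxidation at C4–H of resorcinol 24.
2. Key disconnection C5'–C6': on the C6'=C7' olefin, C6' bears H and C5', and C7' bears a methyl cis to C5' and C8' trans to it. This is the syn adduct of CH3 and C5' across a terminal alkyne C6'≡C7'; the aromatic ring (as a bis-MOM resorcinol ether) and the other olefins are inert to Al, Zn and Pd. Hence alkyne 20 (C6'–C24'), a methyl from Me3Al and primary bromide 16 (ring plus C1'–C5') are joined in one three-component operation.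
3. 16: aryl–C1' bond by allylation of ortho-metalated arene 6 with (E)-allylic bromide 11, which comes from the same syn-methylalumination on the C4 alkyne 7 with formaldehyde as electrophile.
4. 6: from orcinol by MOM protection, ortho-lithiation/oxygenation of the carbon between the two oxygens, and O-methylation. 20: from (2E,6E,10E)-geranylgeraniol via the bromide and a propargyl anion equivalent.

Key step: step 11

Remark: orcinol (1), silyl ether 7 and all-E geranylgeraniol (17) are taken as commercial; the target is written as the 3-hydroxy-1,4-quinone tautomer, on which oxidation of 24 at its only free ring carbon converges through either phenoxyl radical.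

**Route**

Step 1
Reactants: 1 orcinol (5-methylbenzene-1,3-diol)
Product: 2 1,3-bis(methoxymethoxy)-5-methylbenzene
Conditions: MOMCl, i-Pr2NEt, CH2Cl2, 0 °C to rt
Reagents that add atoms: chloromethyl methyl ether, COCCl
Why: Williamson-type O-alkylation of both phenols by the reactive α-chloro ether (MOM protection), which also installs the directing groups for both later ortho-lithiations.

Step 2
Reactants: 2 1,3-bis(methoxymethoxy)-5-methylbenzene
Product: 5 2,6-bis(methoxymethoxy)-4-methylphenol, via aryllithium 3 (not isolated), via lithium aryltrimethoxyborate 4 (not isolated)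
Conditions: n-BuLi, THF, 0 °C to rt; B(OMe)3, −78 °C to rt; then AcOH, 30% H2O2, 0 °C to rt
Reagents that add atoms: hydrogen peroxide, OO
Why: Directed ortho-metalation at the ring carbon flanked by the two OMOM groups, borylation and oxidative 1,2-aryl shift from boron to oxygen (boronate oxidation) should give the phenol.

Step 3
Reactants: 5 2,6-bis(methoxymethoxy)-4-methylphenol
Product: 6 2-methoxy-1,3-bis(methoxymethoxy)-5-methylbenzene
Conditions: MeI, K2CO3, acetone, reflux
Reagents that add atoms: iodomethane, CI
Why: Williamson methylation of the phenol installs the only methoxy group of the target (O2) between the two masked hydroxyls.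

Step 4
Reactants: 7 tert-butyl(but-3-yn-1-yloxy)dimethylsilane
Product: 10 (2E)-5-(tert-butyldimethylsilyloxy)-3-methylpent-2-en-1-ol, via alkenyldimethylalane 8 (not isolated), via lithium alkenylalanate 9 (not isolated)
Conditions: Me3Al, Cp2ZrCl2 (0.25 equiv), CH2Cl2, 0 °C to rt; volatiles removed; n-BuLi, hexane/THF, −78 to 0 °C; (CH2O)n, THF, rt; aq. KNaC4H4O6
Reagents that add atoms: trimethylaluminium, C[Al](C)C; formaldehyde (as paraformaldehyde), C=O
Why: Negishi zirconium-catalysed carboalumination adds CH3–Al syn across the terminal alkyne with aluminium on the terminal carbon, and hydroxymethylation of the derived alanate by formaldehyde proceeds with retention, so CH2OH and CH3 end up cis (the E geometry of the future C2'=C3' olefin).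

Step 5
Reactants: 10 (2E)-5-(tert-butyldimethylsilyloxy)-3-methylpent-2-en-1-ol
Product: 11 (2E)-1-bromo-5-(tert-butyldimethylsilyloxy)-3-methylpent-2-ene
Conditions: CBr4, PPh3, CH2Cl2, 0 °C
Reagents that add atoms: carbon tetrabromide, BrC(Br)(Br)Br
Why: Appel bromination is an SN2 displacement at the primary allylic carbon under neutral conditions, so neither allylic transposition nor loss of the silyl ether or of the E geometry is expected.

Step 6
Reactants: 6 2-methoxy-1,3-bis(methoxymethoxy)-5-methylbenzene; 11 (2E)-1-bromo-5-(tert-butyldimethylsilyloxy)-3-methylpent-2-ene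
Product: 14 tert-butyl{[(3E)-5-[3-methoxy-2,4-bis(methoxymethoxy)-6-methylphenyl]-3-methylpent-3-en-1-yl]oxy}dimethylsilane, via aryllithium 12 (not isolated), via arylcopper 13 (not isolated)
Conditions: n-BuLi, THF, 0 °C to rt; CuBr·SMe2 (1 equiv), −78 to −40 °C; 11, −78 °C to rt
Reagents that add atoms: none
Why: Directed ortho-metalation next to an OMOM group (the two free ring positions are equivalent by symmetry) followed by SN2 allylic substitution of the arylcopper at the unhindered primary carbon of 11, the standard prenylation of MOM-protected phenols, should form the aryl–C1' bond with the E olefin untouched.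

Step 7
Reactants: 14 tert-butyl{[(3E)-5-[3-methoxy-2,4-bis(methoxymethoxy)-6-methylphenyl]-3-methylpent-3-en-1-yl]oxy}dimethylsilane
Product: 15 (3E)-5-[3-methoxy-2,4-bis(methoxymethoxy)-6-methylphenyl]-3-methylpent-3-en-1-ol
Conditions: Bu4NF, THF, 0 °C to rt
Reagents that add atoms: none
Why: Fluoride-mediated desilylation of the primary silyl ether, to which the aryl MOM ethers and the olefin are inert.

Step 8
Reactants: 15 (3E)-5-[3-methoxy-2,4-bis(methoxymethoxy)-6-methylphenyl]-3-methylpent-3-en-1-ol
Product: 16 2-[(2E)-5-bromo-3-methylpent-2-en-1-yl]-4-methoxy-3,5-bis(methoxymethoxy)-1-methylbenzene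
Conditions: CBr4, PPh3, CH2Cl2, 0 °C to rt
Reagents that add atoms: carbon tetrabromide, BrC(Br)(Br)Br
Why: Appel bromination of the primary alcohol under neutral conditions should leave the acid-labile MOM ethers and the trisubstituted olefin intact and place the leaving group on C5'.

Step 9
Reactants: 17 (2E,6E,10E)-geranylgeraniol
Product: 18 (2E,6E,10E)-geranylgeranyl bromide
Conditions: PBr3 (0.4 equiv), Et2O, −10 to 0 °C
Reagents that add atoms: phosphorus tribromide, BrP(Br)Br
Why: Standard conversion of a primary allylic alcohol into the allylic bromide with PBr3 at low temperature, an SN2 process that keeps the 2E geometry.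

Step 10
Reactants: 18 (2E,6E,10E)-geranylgeranyl bromide
Product: 20 (5E,9E,13E)-6,10,14,18-tetramethylnonadeca-5,9,13,17-tetraen-1-yne, via alkynylsilane 19 (not isolated)
Conditions: 1-(trimethylsilyl)propyne, n-BuLi, THF, −78 to −20 °C; 18, −78 °C to rt; then K2CO3 (cat.), MeOH, rt
Reagents that add atoms: 1-(trimethylsilyl)propyne, CC#C[Si](C)(C)C
Why: SN2 alkylation of the silyl-stabilised propargyllithium at the primary allylic carbon (the silyl group suppresses allenic attack) followed by base-catalysed protodesilylation of the alkynylsilane should give the skipped enyne.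

Step 11
Reactants: 20 (5E,9E,13E)-6,10,14,18-tetramethylnonadeca-5,9,13,17-tetraen-1-yne; 16 2-[(2E)-5-bromo-3-methylpent-2-en-1-yl]-4-methoxy-3,5-bis(methoxymethoxy)-1-methylbenzene
Product: 23 2-[(2E,6E,10E,14E,18E)-3,7,11,15,19,23-hexamethyltetracosa-2,6,10,14,18,22-hexaen-1-yl]-4-methoxy-3,5-bis(methoxymethoxy)-1-methylbenzene, via alkenyldimethylalane 21 (not isolated), via alkenylzinc bromide 22 (not isolated)
Conditions: 20 (1.5 equiv), Me3Al, Cp2ZrCl2 (10 mol%), CH2Cl2, 0 °C to rt; volatiles removed in vacuo; ZnBr2, THF, 0 °C; then 16, Pd2(dba)3 (2 mol%), PCyp3 (8 mol%), N-methylimidazole, THF/NMP, 80 °C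
Reagents that add atoms: trimethylaluminium, C[Al](C)C
Why: Proposed new method: zirconium-catalysed syn-methylalumination of the terminal alkyne (Negishi carboalumination) puts CH3 on C7' and aluminium on C6', ZnBr2 shuttles the alkenyl group from aluminium to zinc, and the (E)-alkenylzinc bromide is coupled with the unactivated primary bromide by a zerovalent palladium/tricyclopentylphosphine catalyst through SN2-type oxidative addition at C5', transmetalation and reductive elimination with retention at C6'. The closest known reactions are the one-pot carboalumination/palladium- or nickel-catalysed coupling of alkenylalanes with aryl, alkenyl, allyl and benzyl halides (with zinc salts as shuttle) and the Negishi coupling of preformed alkenylzinc halides with β-hydrogen-bearing primary alkyl bromides under exactly this catalyst system; their union in one flask on an alkyl electrophile is the untested part. No ring is closed and no stereocentre is created; the only stereochemical element, the C6'=C7' geometry, is fixed as E by the syn addition (CH3 and metal cis) and by stereoretentive transmetalation and reductive elimination. The step needs terminal regioselectivity of the carbometalation, secured by the monosubstituted alkyne with all trisubstituted olefins inert to Me3Al/zirconocene; transfer of the sp2 alkenyl group in preference to methyl, which is why excess Me3Al is stripped before zinc is added; and coupling faster than β-hydride elimination of the homoallylpalladium intermediate, secured by the bulky electron-rich phosphine. Three components (20, a methyl from Me3Al, 16) thus deliver the C5'–C6' bond, the C7' methyl branch and the (E)-olefin in one operation.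

Step 12
Reactants: 23 2-[(2E,6E,10E,14E,18E)-3,7,11,15,19,23-hexamethyltetracosa-2,6,10,14,18,22-hexaen-1-yl]-4-methoxy-3,5-bis(methoxymethoxy)-1-methylbenzene
Product: 24 4-[(2E,6E,10E,14E,18E)-3,7,11,15,19,23-hexamethyltetracosa-2,6,10,14,18,22-hexaen-1-yl]-2-methoxy-5-methylbenzene-1,3-diol
Conditions: HCl (0.5 M in MeOH), THF, 0 °C to rt, argon
Reagents that add atoms: none
Why: Acid-catalysed acetal solvolysis (transacetalisation to methanol) of the two aryl MOM ethers, run dilute and cold so that the ortho phenol does not add to the C2'=C3' olefin.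

Step 13
Reactants: 24 4-[(2E,6E,10E,14E,18E)-3,7,11,15,19,23-hexamethyltetracosa-2,6,10,14,18,22-hexaen-1-yl]-2-methoxy-5-methylbenzene-1,3-diol
Product: 25 3-demethylubiquinone-6 (2-[(all-E)-hexaprenyl]-5-hydroxy-6-methoxy-3-methylcyclohexa-2,5-diene-1,4-dione)
Conditions: (KO3S)2NO (Fremy's salt, 2.5 equiv), aq. KH2PO4, acetone/THF, 0 °C to rt
Reagents that add atoms: dipotassium nitrosodisulfonate (Fremy's salt), [K+].[K+].[O]N(S(=O)(=O)[O-])S(=O)(=O)[O-]
Why: Teuber oxidation: the phenoxyl radical is trapped by a second nitroxyl at the only unsubstituted ring carbon (C4, para to O1 and ortho to O3), and loss of imidodisulfonate should give the 3-hydroxy-1,4-quinone whichever hydroxyl is oxidised first, while the olefins are inert to the reagent.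

**Compound list**
1 | orcinol (5-methylbenzene-1,3-diol) | Cc1cc(O)cc(O)c1 | starting material
2 | 1,3-bis(methoxymethoxy)-5-methylbenzene | COCOc1cc(C)cc(OCOC)c1 | intermediate
3 | [2,6-bis(methoxymethoxy)-4-methylphenyl]lithium | [Li]c1c(OCOC)cc(C)cc1OCOC | intermediate
4 | lithium [2,6-bis(methoxymethoxy)-4-methylphenyl]trimethoxyborate | [Li+].CO[B-](OC)(OC)c1c(OCOC)cc(C)cc1OCOC | intermediate
5 | 2,6-bis(methoxymethoxy)-4-methylphenol | COCOc1cc(C)cc(OCOC)c1O | intermediate
6 | 2-methoxy-1,3-bis(methoxymethoxy)-5-methylbenzene | COCOc1cc(C)cc(OCOC)c1OC | intermediate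
7 | tert-butyl(but-3-yn-1-yloxy)dimethylsilane | C#CCCO[Si](C)(C)C(C)(C)C | starting material
8 | [(1E)-4-(tert-butyldimethylsilyloxy)-2-methylbut-1-en-1-yl]dimethylalumane | C[Al](C)/C=C(\C)CCO[Si](C)(C)C(C)(C)C | intermediate
9 | lithium butyl[(1E)-4-(tert-butyldimethylsilyloxy)-2-methylbut-1-en-1-yl]dimethylalanate | [Li+].CCCC[Al-](C)(C)/C=C(\C)CCO[Si](C)(C)C(C)(C)C | intermediate
10 | (2E)-5-(tert-butyldimethylsilyloxy)-3-methylpent-2-en-1-ol | OC/C=C(\C)CCO[Si](C)(C)C(C)(C)C | intermediate
11 | (2E)-1-bromo-5-(tert-butyldimethylsilyloxy)-3-methylpent-2-ene | BrC/C=C(\C)CCO[Si](C)(C)C(C)(C)C | intermediate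
12 | [3-methoxy-2,4-bis(methoxymethoxy)-6-methylphenyl]lithium | [Li]c1c(C)cc(OCOC)c(OC)c1OCOC | intermediate
13 | [3-methoxy-2,4-bis(methoxymethoxy)-6-methylphenyl]copper | [Cu]c1c(C)cc(OCOC)c(OC)c1OCOC | intermediate
14 | tert-butyl{[(3E)-5-[3-methoxy-2,4-bis(methoxymethoxy)-6-methylphenyl]-3-methylpent-3-en-1-yl]oxy}dimethylsilane | COCOc1cc(C)c(C/C=C(\C)CCO[Si](C)(C)C(C)(C)C)c(OCOC)c1OC | intermediate
15 | (3E)-5-[3-methoxy-2,4-bis(methoxymethoxy)-6-methylphenyl]-3-methylpent-3-en-1-ol | COCOc1cc(C)c(C/C=C(\C)CCO)c(OCOC)c1OC | intermediate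
16 | 2-[(2E)-5-bromo-3-methylpent-2-en-1-yl]-4-methoxy-3,5-bis(methoxymethoxy)-1-methylbenzene | COCOc1cc(C)c(C/C=C(\C)CCBr)c(OCOC)c1OC | intermediate
17 | (2E,6E,10E)-geranylgeraniol, (2E,6E,10E)-3,7,11,15-tetramethylhexadeca-2,6,10,14-tetraen-1-ol | OC/C=C(\C)CC/C=C(\C)CC/C=C(\C)CCC=C(C)C | starting material
18 | (2E,6E,10E)-geranylgeranyl bromide, (2E,6E,10E)-1-bromo-3,7,11,15-tetramethylhexadeca-2,6,10,14-tetraene | BrC/C=C(\C)CC/C=C(\C)CC/C=C(\C)CCC=C(C)C | intermediate
19 | trimethyl[(5E,9E,13E)-6,10,14,18-tetramethylnonadeca-5,9,13,17-tetraen-1-yn-1-yl]silane | C[Si](C)(C)C#CCC/C=C(\C)CC/C=C(\C)CC/C=C(\C)CCC=C(C)C | intermediate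
20 | (5E,9E,13E)-6,10,14,18-tetramethylnonadeca-5,9,13,17-tetraen-1-yne | C#CCC/C=C(\C)CC/C=C(\C)CC/C=C(\C)CCC=C(C)C | intermediate
21 | dimethyl[(1E,5E,9E,13E)-2,6,10,14,18-pentamethylnonadeca-1,5,9,13,17-pentaen-1-yl]alumane | C[Al](C)/C=C(\C)CC/C=C(\C)CC/C=C(\C)CC/C=C(\C)CCC=C(C)C | intermediate
22 | bromo[(1E,5E,9E,13E)-2,6,10,14,18-pentamethylnonadeca-1,5,9,13,17-pentaen-1-yl]zinc | Br[Zn]/C=C(\C)CC/C=C(\C)CC/C=C(\C)CC/C=C(\C)CCC=C(C)C | intermediate
23 | 2-[(2E,6E,10E,14E,18E)-3,7,11,15,19,23-hexamethyltetracosa-2,6,10,14,18,22-hexaen-1-yl]-4-methoxy-3,5-bis(methoxymethoxy)-1-methylbenzene | COCOc1cc(C)c(C/C=C(\C)CC/C=C(\C)CC/C=C(\C)CC/C=C(\C)CC/C=C(\C)CCC=C(C)C)c(OCOC)c1OC | intermediate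
24 | 4-[(2E,6E,10E,14E,18E)-3,7,11,15,19,23-hexamethyltetracosa-2,6,10,14,18,22-hexaen-1-yl]-2-methoxy-5-methylbenzene-1,3-diol | COc1c(O)cc(C)c(C/C=C(\C)CC/C=C(\C)CC/C=C(\C)CC/C=C(\C)CC/C=C(\C)CCC=C(C)C)c1O | intermediate
25 | 3-demethylubiquinone-6 | COC1=C(O)C(=O)C(C)=C(C/C=C(\C)CC/C=C(\C)CC/C=C(\C)CC/C=C(\C)CC/C=C(\C)CCC=C(C)C)C1=O | target

**Step count and risks**
Total step count: 13. Longest linear sequence: 9 steps (steps 1, 2, 3, 6, 7, 8, 11, 12, 13 from orcinol).

Step 11 (bears the new-method label). What may go wrong: transfer of methyl instead of the alkenyl group from the mixed alkenyl(methyl)metal species, β-hydride elimination or reduction at the alkylpalladium stage, and inhibition of the palladium catalyst by aluminium or zirconium residues. The fallback uses known chemistry, sets out from 20 and 16 and comes back at 23. Alkyne 20 is carboaluminated as in step 11 to alane 21, and iodinolysis (I2, THF, −30 °C) with retention should give (1E,5E,9E,13E)-1-iodo-2,6,10,14,18-pentamethylnonadeca-1,5,9,13,17-pentaene F1. Bromide 16 is converted by LiCl-mediated zinc insertion (Zn dust, LiCl, THF, 50 °C) into {(3E)-5-[3-methoxy-2,4-bis(methoxymethoxy)-6-methylphenyl]-3-methylpent-3-en-1-yl}zinc bromide F2. Negishi coupling of F2 with F1 (PdCl2(dppf), THF, rt to 45 °C), the established alkylzinc/alkenyl iodide coupling with retention of olefin geometry, forms the same C5'–C6' bond and should give 23.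

Step 6. What may go wrong: incomplete or misdirected lithiation, and slow transfer of the doubly ortho-substituted aryl group from copper, so that protonation, biaryl homocoupling or SN2' attack compete. The fallback sets out from 6 and 7 and comes back at 14; it forms C1'–C2' instead of aryl–C1'. Aryllithium 12 is quenched with paraformaldehyde to give [3-methoxy-2,4-bis(methoxymethoxy)-6-methylphenyl]methanol F3. Appel chlorination (PPh3, CCl4, CH2Cl2, 0 °C) should give 2-(chloromethyl)-4-methoxy-3,5-bis(methoxymethoxy)-1-methylbenzene F4, which is used at once because such electron-rich benzylic chlorides tend to self-alkylate. Nickel-catalysed coupling of F4 with alkenylalane 8 (from 7 as in step 4, without the butyllithium/formaldehyde stage; zerovalent nickel catalyst from NiCl2(PPh3)2 and n-BuLi, THF, rt), a known alkenylalane/benzylic chloride coupling with retention, should deliver 14 directly.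

Step 12. What may go wrong: proton-induced cyclisation of the freed ortho phenol onto the C2'=C3' olefin (chroman formation) and acid-promoted addition or cyclisation along the polyene during acetal solvolysis. The fallback sets out from 23 and comes back at 24. Under non-protic, buffered conditions (TMSOTf, 2,2'-bipyridyl, CH2Cl2/MeCN, 0 °C) the aryl MOM ethers are exchanged for silyl groups, which should give the 1,3-bis(trimethylsilyl) ether of 24 F5. The aryl silyl ethers are then hydrolysed during a mild aqueous work-up (water, trace K2CO3, 0 °C) to give 24.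

**Further compounds**
F1 | step 11 | (1E,5E,9E,13E)-1-iodo-2,6,10,14,18-pentamethylnonadeca-1,5,9,13,17-pentaene | I/C=C(\C)CC/C=C(\C)CC/C=C(\C)CC/C=C(\C)CCC=C(C)C
F2 | step 11 | {(3E)-5-[3-methoxy-2,4-bis(methoxymethoxy)-6-methylphenyl]-3-methylpent-3-en-1-yl}zinc bromide | COCOc1cc(C)c(C/C=C(\C)CC[Zn]Br)c(OCOC)c1OC
F3 | step 6 | [3-methoxy-2,4-bis(methoxymethoxy)-6-methylphenyl]methanol | COCOc1cc(C)c(CO)c(OCOC)c1OC
F4 | step 6 | 2-(chloromethyl)-4-methoxy-3,5-bis(methoxymethoxy)-1-methylbenzene | COCOc1cc(C)c(CCl)c(OCOC)c1OC
F5 | step 12 | 1,3-bis(trimethylsilyl) ether of 24 | COc1c(O[Si](C)(C)C)cc(C)c(C/C=C(\C)CC/C=C(\C)CC/C=C(\C)CC/C=C(\C)CC/C=C(\C)CCC=C(C)C)c1O[Si](C)(C)C
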